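**Retrosynthetic overview**
1. Ring B is closed last, as in shikonin/alkannin biosynthesis, where the oxidised geranyl chain closes onto the hydroquinone. A 2-furyl-1,4-benzoquinone (furan = masked (Z)-enedial, the counterpart of 3''-oxo-geranylhydroquinone) is opened by water, the formyl carbon attacks ring A, and the leuco product is dehydrogenated.
2. The furylquinone comes from C–C union of bought ring A (1,4-benzoquinone) with the free α-carbon of a 3-substituted furan, the counterpart of prenylation of the hydroquinone nucleus.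
3. The furan already carries the whole side chain as the ester of (S)-1-(furan-3-yl)-4-methylpent-3-en-1-ol with 3-acetoxy-3-methylbutanoic acid. The ester goes on before annulation because a free C-1′ hydroxyl would cyclodehydrate with the enal.
4. C-1′ (S) is set by Brown allylboration of furan-3-carbaldehyde; cross-metathesis with 2-methyl-2-butene makes the prenyl terminus.
5. Ring order: ring A is bought; ring B is the only ring formed, in the last step.

Assumption: the SMILES descriptor corresponds to S at C-1′ (alkannin series), and (−)-B-allyldiisopinocampheylborane is bought as its commercial pentane solution.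

**Step 1**
Reactants: 1 furan-3-carbaldehyde
Product: 3 (S)-1-(furan-3-yl)but-3-en-1-ol, via O-borinate 2 (not isolated)
Conditions: (−)-Ipc2B(allyl) (1 M in pentane, 1.2 equiv), Et2O, −100 °C; then HOCH2CH2NH2, rt
Reagents that add atoms: (−)-B-allyldiisopinocampheylborane (Ipc groups from (+)-α-pinene), C=CCB([C@@H]1C[C@@H]2C[C@H]([C@H]1C)C2(C)C)[C@@H]1C[C@@H]2C[C@H]([C@H]1C)C2(C)C
Why: Brown asymmetric allylboration delivers the allyl group through a chair Zimmerman–Traxler transition state to the Si face of the aldehyde, giving the S carbinol (3-furyl outranks allyl, as for benzaldehyde giving (S)-1-phenylbut-3-en-1-ol), and ethanolamine then frees the alcohol from borinate 2.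

**Step 2**
Reactants: 3 (S)-1-(furan-3-yl)but-3-en-1-ol
Product: 4 (S)-1-(furan-3-yl)-4-methylpent-3-en-1-ol
Conditions: second-generation Grubbs catalyst RuCl2(=CHPh)(PCy3)(H2IMes) (3 mol %), 2-methyl-2-butene (neat), 35 °C
Reagents that add atoms: 2-methyl-2-butene, CC=C(C)C
Why: Olefin cross-metathesis of the terminal (type 1) alkene with excess 2-methyl-2-butene installs the isopropylidene terminus with loss of volatile propene, leaving furan, free alcohol and stereocentre untouched.

**Step 3**
Reactants: 5 3-hydroxy-3-methylbutanoic acid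
Product: 7 3-acetoxy-3-methylbutanoic acid, via mixed anhydride 6 (not isolated)
Conditions: Ac2O (3 equiv), Sc(OTf)3 (1 mol %), MeCN, −20 → 0 °C; then H2O–THF, rt
Reagents that add atoms: acetic anhydride, CC(=O)OC(C)=O
Why: Sc(OTf)3-catalysed acylation with Ac2O acetylates tertiary alcohols at low temperature without elimination; the carboxyl group is acetylated too (mixed anhydride 6) and is regenerated by mild hydrolysis, which the tertiary acetate survives.

**Step 4**
Reactants: 4 (S)-1-(furan-3-yl)-4-methylpent-3-en-1-ol; 7 3-acetoxy-3-methylbutanoic acid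
Product: 9 (S)-1-(furan-3-yl)-4-methylpent-3-en-1-yl 3-acetoxy-3-methylbutanoate, via O-acylisourea 8 (not isolated)
Conditions: DCC (1.2 equiv), DMAP (0.1 equiv), CH2Cl2, 0 °C → rt
Reagents that add atoms: none
Why: Steglich esterification acylates the secondary alcohol on oxygen, so the C–O bond at the stereocentre is never broken and S is retained, while low temperature and catalytic DMAP limit β-elimination of the tertiary acetate.

**Step 5**
Reactants: 9 (S)-1-(furan-3-yl)-4-methylpent-3-en-1-yl 3-acetoxy-3-methylbutanoate; 10 1,4-benzoquinone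
Product: 12 (S)-1-[5-(3,6-dioxocyclohexa-1,4-dien-1-yl)furan-3-yl]-4-methylpent-3-en-1-yl 3-acetoxy-3-methylbutanoate, via furylhydroquinone 11 (not isolated)
Conditions: 10 (3 equiv), Sc(OTf)3 (5 mol %), MeCN, 4 Å molecular sieves, 0 °C → rt
Reagents that add atoms: none
Why: Lewis acid-catalysed Friedel–Crafts-type conjugate addition of the furan α-carbon to the quinone (the classical substitutive addition of furans to quinones) occurs at the less hindered C-5 to give 11, which a second equivalent of quinone dehydrogenates to the furylquinone; attack at either α-carbon would lead to the same naphthazarin in step 6.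

**Step 6**
Reactants: 12 (S)-1-[5-(3,6-dioxocyclohexa-1,4-dien-1-yl)furan-3-yl]-4-methylpent-3-en-1-yl 3-acetoxy-3-methylbutanoate
Product: 16 (S)-1-(5,8-dihydroxy-1,4-dioxo-1,4-dihydronaphthalen-2-yl)-4-methylpent-3-en-1-yl 3-acetoxy-3-methylbutanoate, via aroyl enal 13 (not isolated), via carbinol 14 (not isolated), via leuco tetraol 15 (not isolated)
Conditions: Sc(OTf)3 (10 mol %), MeCN–H2O (9:1), 1,4-benzoquinone 10 (1.2 equiv), 50 °C, dark
Reagents that add atoms: water, O
Why: Proposed new method: the acid-activated quinone turns the furan into a vinylogous furfuryl-type oxocarbenium ion, so water adds at the free furan C-5 and the ring opens with internal redox (quinone to hydroquinone, furan to (Z)-aroyl enal 13; closest precedents are the first stage of the Piancatelli rearrangement and Stenhouse furan opening); the formyl carbon is then attacked by ring A ortho to the free hydroxyl (intramolecular Friedel–Crafts hydroxyalkylation, Bradsher/Marschalk-type) to give 14, which enolises to 15 and is dehydrogenated at once by 10 before the leuco form can lose its C-1′ carboxylate, mirroring the biosynthetic closure of 3''-oxo-geranylhydroquinone without touching C-1′ (S retained).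

**Compound list**
1 | furan-3-carbaldehyde | O=Cc1ccoc1 | starting material
2 | (S)-1-(furan-3-yl)but-3-en-1-yl diisopinocampheylborinate (not isolated) | O([C@@H](CC=C)c1ccoc1)B([C@@H]1C[C@@H]2C[C@H]([C@H]1C)C2(C)C)[C@@H]1C[C@@H]2C[C@H]([C@H]1C)C2(C)C | intermediate
3 | (S)-1-(furan-3-yl)but-3-en-1-ol | O[C@@H](CC=C)c1ccoc1 | intermediate
4 | (S)-1-(furan-3-yl)-4-methylpent-3-en-1-ol | O[C@@H](CC=C(C)C)c1ccoc1 | intermediate
5 | 3-hydroxy-3-methylbutanoic acid | CC(C)(O)CC(=O)O | starting material
6 | acetic 3-acetoxy-3-methylbutanoic anhydride (not isolated) | CC(=O)OC(C)(C)CC(=O)OC(C)=O | intermediate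
7 | 3-acetoxy-3-methylbutanoic acid | CC(=O)OC(C)(C)CC(=O)O | intermediate
8 | N,N′-dicyclohexyl-O-(3-acetoxy-3-methylbutanoyl)isourea (not isolated) | CC(=O)OC(C)(C)CC(=O)OC(=NC1CCCCC1)NC1CCCCC1 | intermediate
9 | (S)-1-(furan-3-yl)-4-methylpent-3-en-1-yl 3-acetoxy-3-methylbutanoate | CC(=O)OC(C)(C)CC(=O)O[C@@H](CC=C(C)C)c1ccoc1 | intermediate
10 | 1,4-benzoquinone | O=C1C=CC(=O)C=C1 | starting material
11 | (S)-1-[5-(2,5-dihydroxyphenyl)furan-3-yl]-4-methylpent-3-en-1-yl 3-acetoxy-3-methylbutanoate (not isolated) | CC(=O)OC(C)(C)CC(=O)O[C@@H](CC=C(C)C)c1coc(c1)-c1cc(O)ccc1O | intermediate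
12 | (S)-1-[5-(3,6-dioxocyclohexa-1,4-dien-1-yl)furan-3-yl]-4-methylpent-3-en-1-yl 3-acetoxy-3-methylbutanoate | CC(=O)OC(C)(C)CC(=O)O[C@@H](CC=C(C)C)c1coc(c1)C1=CC(=O)C=CC1=O | intermediate
13 | (2Z,4S)-1-(2,5-dihydroxyphenyl)-3-formyl-7-methyl-1-oxoocta-2,6-dien-4-yl 3-acetoxy-3-methylbutanoate (not isolated) | CC(=O)OC(C)(C)CC(=O)O[C@@H](CC=C(C)C)/C(C=O)=C/C(=O)c1cc(O)ccc1O | intermediate
14 | (S)-4-methyl-1-(1,5,8-trihydroxy-4-oxo-1,4-dihydronaphthalen-2-yl)pent-3-en-1-yl 3-acetoxy-3-methylbutanoate, both carbinol epimers (not isolated) | CC(=O)OC(C)(C)CC(=O)O[C@@H](CC=C(C)C)C1=CC(=O)c2c(O)ccc(O)c2C1O | intermediate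
15 | (S)-4-methyl-1-(1,4,5,8-tetrahydroxynaphthalen-2-yl)pent-3-en-1-yl 3-acetoxy-3-methylbutanoate, leuco form (not isolated) | CC(=O)OC(C)(C)CC(=O)O[C@@H](CC=C(C)C)c1cc(O)c2c(O)ccc(O)c2c1O | intermediate
16 | (S)-1-(5,8-dihydroxy-1,4-dioxo-1,4-dihydronaphthalen-2-yl)-4-methylpent-3-en-1-yl 3-acetoxy-3-methylbutanoate (β-acetoxyisovalerylalkannin) | CC(=O)OC(C)(C)CC(=O)O[C@@H](CC=C(C)C)C1=CC(=O)c2c(O)ccc(O)c2C1=O | target

**Totals**
Total steps: 6. Longest linear sequence: 5 (steps 1, 2, 4, 5, 6); step 3 is a one-step side branch.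

**Steps most likely to fail**

Step 6 (key cascade) is the riskiest. Water may not add to the furylquinone, the arene-onto-aldehyde closure ortho to the aroyl group may be slow under acid mild enough for the prenyl alkene, and the leuco stage can lose the C-1′ carboxylate. The fallback sets out from 12 and returns at 16. It replaces the redox-neutral opening by an external oxidant and the acid closure by a phenoxide closure. Compound 12 is reduced (Na2S2O4, EtOAc–H2O) to 11 and silylated (TBSCl, imidazole, DMF) to the bis(tert-butyldimethylsilyl) ether F1. Singlet-oxygen [4+2] photo-oxygenation of the aryl furan (O2, methylene blue, hν, CH2Cl2, −78 °C; then Me2S) is faster than the ene reaction of the trisubstituted alkene and gives the silylated (Z)-aroyl enal F2. Buffered fluoride (Bu4NF–AcOH, THF, 0 °C) in the presence of 10 unmasks the phenoxide, which closes onto the aldehyde (Marschalk-type) and is dehydrogenated to 16.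

Step 5 (quinone–furan union) is next. The 3-furylcarbinyl ester may ionise under Lewis acid, and over-arylation of the quinone is possible. The fallback sets out from 9 and returns at 12. Sterically controlled C–H borylation of the furan at C-5 ([Ir(OMe)(cod)]2, 4,4′-di-tert-butyl-2,2′-bipyridine, B2pin2, hexane, rt) gives the pinacol boronate F3. Oxidative boron-Heck-type coupling with excess 10 (Pd(OAc)2 cat., acetone–H2O, rt; the quinone also reoxidises the catalyst) gives 12 under near-neutral conditions.

Step 4 (esterification) is third. The activated β-acetoxy acid can eliminate acetate to give the 3-methylbut-2-enoate instead. The fallback sets out from 4 and returns at 9, building the acyl chain on the substrate. Acetylation of 4 (Ac2O, pyridine) gives the acetate F4. Its lithium enolate (lithium diisopropylamide, THF, −78 °C) adds to acetone to give the β-hydroxy ester F5. Acetylation of the tertiary alcohol (Ac2O, DMAP, Et3N, CH2Cl2) gives 9.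

**Further compounds**
F1 | step 6 | (S)-1-{5-[2,5-bis(tert-butyldimethylsilyloxy)phenyl]furan-3-yl}-4-methylpent-3-en-1-yl 3-acetoxy-3-methylbutanoate | CC(=O)OC(C)(C)CC(=O)O[C@@H](CC=C(C)C)c1coc(c1)-c1cc(O[Si](C)(C)C(C)(C)C)ccc1O[Si](C)(C)C(C)(C)C
F2 | step 6 | (2Z,4S)-1-[2,5-bis(tert-butyldimethylsilyloxy)phenyl]-3-formyl-7-methyl-1-oxoocta-2,6-dien-4-yl 3-acetoxy-3-methylbutanoate | CC(=O)OC(C)(C)CC(=O)O[C@@H](CC=C(C)C)/C(C=O)=C/C(=O)c1cc(O[Si](C)(C)C(C)(C)C)ccc1O[Si](C)(C)C(C)(C)C
F3 | step 5 | (S)-4-methyl-1-[5-(4,4,5,5-tetramethyl-1,3,2-dioxaborolan-2-yl)furan-3-yl]pent-3-en-1-yl 3-acetoxy-3-methylbutanoate | CC(=O)OC(C)(C)CC(=O)O[C@@H](CC=C(C)C)c1coc(c1)B1OC(C)(C)C(C)(C)O1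
F4 | step 4 | (S)-1-(furan-3-yl)-4-methylpent-3-en-1-yl acetate | CC(=O)O[C@@H](CC=C(C)C)c1ccoc1
F5 | step 4 | (S)-1-(furan-3-yl)-4-methylpent-3-en-1-yl 3-hydroxy-3-methylbutanoate | CC(C)(O)CC(=O)O[C@@H](CC=C(C)C)c1ccoc1
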